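With the ring numbered C1 (C=O), C2=C3, C4 (CHOH), C5 (tertiary carbinol carrying the C17 chain) and C6, the plan rests on breaking C4–C5. The cis-4,5-diol is a reduced α-ketol, and C5 together with its chain is the carbonyl carbon of an oleoyl ketone. A chiral N-heterocyclic carbene makes the C4 aldehyde nucleophilic and lets it add to that ketone. One operation therefore forms C4–C5, closes the six-membered carbocycle and fixes the C5 quaternary stereocentre. The substrate is an acyclic 1,6-keto-aldehyde (C4 through C3, C2, C1, C6 to C5) whose C1 carbonyl is stored as a dioxolane.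

Key step: step 6

Remark: the target SMILES decodes as (4R,5S) with the two hydroxyls cis; the sense of induction of the triazolium antipode named in step 6 is assigned from the hydrogen-bonded transition-state model, and its equally available (5aR,10bS) antipode would be used instead, with nothing else changed, if the first batch proves to be the (R)-ketol.

Step 1
Reactants: 1 pent-4-yn-1-ol
Product: 2 tert-butyldimethyl(pent-4-yn-1-yloxy)silane
Conditions: TBSCl (1.1 equiv), imidazole (1.5 equiv), CH2Cl2, 0 °C to rt
Reagents that add atoms: tert-butyldimethylsilyl chloride, CC(C)(C)[Si](C)(C)Cl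
Why: Imidazole-promoted O-silylation of the unhindered primary alcohol is routine and leaves the terminal alkyne C–H free for the coupling.

Step 2
Reactants: 2 tert-butyldimethyl(pent-4-yn-1-yloxy)silane; 3 oleoyl chloride [(9Z)-octadec-9-enoyl chloride, freshly distilled]
Product: 4 (14Z)-1-[(tert-butyldimethylsilyl)oxy]tricos-14-en-4-yn-6-one
Conditions: PdCl2(PPh3)2 (2 mol%), CuI (4 mol%), Et3N (1.3 equiv), THF, rt
Reagents that add atoms: none
Why: Acyl Sonogashira coupling, in which the copper acetylide of 2 transmetalates to the acyl-palladium chloride formed from 3 and reductive elimination gives the ynone at room temperature without touching the Z-alkene or the silyl ether.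

Step 3
Reactants: 4 (14Z)-1-[(tert-butyldimethylsilyl)oxy]tricos-14-en-4-yn-6-one; 5 ethylene glycol
Product: 7 (10Z)-1-{2-[3-(tert-butyldimethylsilyloxy)propyl]-1,3-dioxolan-2-yl}nonadec-10-en-2-one, via β-(2-hydroxyethoxy)enone 6 (not isolated)
Conditions: HOCH2CH2OH (5 equiv), t-BuOK (20 mol%), THF, 0 °C to rt; pH 7 buffer quench
Reagents that add atoms: none
Why: Base-catalysed double oxa-Michael addition, in which glycolate adds to the ynone β-carbon to give vinylogous ester 6 and its pendant hydroxyl then closes 5-exo-trig onto the same carbon, so the ketal forms only at C1 (β to the oleoyl ketone) under conditions that spare the silyl ether.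

Step 4
Reactants: 7 (10Z)-1-{2-[3-(tert-butyldimethylsilyloxy)propyl]-1,3-dioxolan-2-yl}nonadec-10-en-2-one
Product: 8 (10Z)-1-[2-(3-hydroxypropyl)-1,3-dioxolan-2-yl]nonadec-10-en-2-one
Conditions: TBAF (1.2 equiv), AcOH (1.2 equiv), THF, 0 °C to rt
Reagents that add atoms: none
Why: Fluoride-driven desilylation of the primary TBS ether, buffered with acetic acid so that the medium neither opens the β-keto ketal by E1cB nor starts enolate chemistry.

Step 5
Reactants: 8 (10Z)-1-[2-(3-hydroxypropyl)-1,3-dioxolan-2-yl]nonadec-10-en-2-one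
Product: 9 3-{2-[(10Z)-2-oxononadec-10-en-1-yl]-1,3-dioxolan-2-yl}propanal
Conditions: Dess–Martin periodinane (1.2 equiv), NaHCO3 (3 equiv), CH2Cl2, 0 °C to rt
Reagents that add atoms: none
Why: Dess–Martin oxidation takes the primary alcohol to the aldehyde without over-oxidation and, buffered with bicarbonate, leaves the ketal, the ketone and the Z-alkene alone.

Step 6
Reactants: 9 3-{2-[(10Z)-2-oxononadec-10-en-1-yl]-1,3-dioxolan-2-yl}propanal
Product: 10 (7S)-7-[(8Z)-heptadec-8-en-1-yl]-7-hydroxy-1,4-dioxaspiro[4.5]decan-8-one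
Conditions: (5aS,10bR)-2-(pentafluorophenyl)-5a,10b-dihydro-4H,6H-indeno[2,1-b][1,2,4]triazolo[4,3-d][1,4]oxazin-2-ium tetrafluoroborate (15 mol%), Et3N (20 mol%), toluene (0.05 M), rt
Reagents that add atoms: none
Why: The amine frees the triazolylidene, which adds to the C4 aldehyde and after proton transfer gives the nucleophilic enaminol (acyl-anion equivalent); this attacks the C5 ketone with its O–H hydrogen-bonded to the ketone oxygen, and collapse of the adduct regenerates the carbene and leaves the C4 ketone next to the new tertiary carbinol. The closest known reaction type is the enantioselective carbene-catalysed intramolecular crossed aldehyde–ketone benzoin cyclisation to six-membered tertiary α-ketols, which is on record for aliphatic keto-aldehydes. The ring (C4–C3–C2–C1–C6–C5) closes in a 6-exo-trig mode on the ketone carbon. C5 is the only new stereocentre and is controlled by the catalyst: the indane backbone shields one face of the enaminol, and in the hydrogen-bonded, chair-like transition state the C17 chain sits pseudo-equatorially, so a single ketone face is presented. The step needs chemoselectivity for acyl-anion addition over enolate aldol closure to five-membered rings (C6 onto C4, or C3 onto C5) and over intermolecular aldehyde dimerisation; this is secured by a sub-stoichiometric, weakly basic amine, by dilution, by the fact that only the aldehyde can form the enaminol while only the ketone can accept it, and by the gem-dialkoxy C1, which favours the folded chain. The dioxolane also keeps C1 from forming a 1,3-dicarbonyl with C5, whose enolisation would otherwise dominate.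

Step 7
Reactants: 10 (7S)-7-[(8Z)-heptadec-8-en-1-yl]-7-hydroxy-1,4-dioxaspiro[4.5]decan-8-one
Product: 11 (9S)-9-[(8Z)-heptadec-8-en-1-yl]-8,9-bis[(trimethylsilyl)oxy]-1,4-dioxaspiro[4.5]dec-7-ene
Conditions: TMSOTf (3 equiv), Et3N (5 equiv), CH2Cl2, –78 to 0 °C
Reagents that add atoms: trimethylsilyl trifluoromethanesulfonate, C[Si](C)(C)OS(=O)(=O)C(F)(F)F
Why: Soft enolisation and O-silylation with silyl triflate and amine caps the tertiary hydroxyl and gives a single silyl enol ether, because the ketone has α-hydrogens only at C3 (C5 is quaternary), while the dioxolane tolerates these conditions at low temperature and short reaction time.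

Step 8
Reactants: 11 (9S)-9-[(8Z)-heptadec-8-en-1-yl]-8,9-bis[(trimethylsilyl)oxy]-1,4-dioxaspiro[4.5]dec-7-ene
Product: 12 (9S)-9-[(8Z)-heptadec-8-en-1-yl]-9-[(trimethylsilyl)oxy]-1,4-dioxaspiro[4.5]dec-6-en-8-one
Conditions: Pd(OAc)2 (1.1 equiv), MeCN, rt
Reagents that add atoms: none
Why: Saegusa–Ito oxidation, in which the silyl enol ether passes to a palladium(II) enolate and β-hydride elimination, possible only from C2, gives the C2=C3 enone while the quaternary C5 stereocentre is untouched.

Step 9
Reactants: 12 (9S)-9-[(8Z)-heptadec-8-en-1-yl]-9-[(trimethylsilyl)oxy]-1,4-dioxaspiro[4.5]dec-6-en-8-one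
Product: 13 (8R,9S)-9-[(8Z)-heptadec-8-en-1-yl]-9-[(trimethylsilyl)oxy]-1,4-dioxaspiro[4.5]dec-6-en-8-ol
Conditions: NaBH4 (1.2 equiv), CeCl3·7H2O (1.2 equiv), MeOH/THF (3:1), –78 °C; pH 7 buffer work-up
Reagents that add atoms: none
Why: Luche reduction gives clean 1,2-addition, and with the C5–OSiMe3 bond pseudo-axial (chain equatorial) hydride should enter the carbonyl antiperiplanar to that C–O bond (polar α-heteroatom model, on the face away from the silyloxy group and the axial ketal oxygen), which places the new C4 hydroxyl cis to the C5 oxygen, i.e. (8R).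

Step 10
Reactants: 13 (8R,9S)-9-[(8Z)-heptadec-8-en-1-yl]-9-[(trimethylsilyl)oxy]-1,4-dioxaspiro[4.5]dec-6-en-8-ol
Product: 14 (4R,5S)-5-[(8Z)-heptadec-8-en-1-yl]-4,5-dihydroxycyclohex-2-en-1-one
Conditions: 1 M aq. HCl/THF (1:4), 0 °C, short contact; NaHCO3 quench
Reagents that add atoms: water, O
Why: Acid hydrolysis, in which the allylic dioxolane ionises readily to a conjugated oxocarbenium ion that water captures to unveil the C1 enone carbonyl and the tertiary trimethylsilyl ether is cleaved in the same pot, run cold and dilute so that the β-hydroxy ketone does not dehydrate towards the hydroquinone and neither stereocentre is touched.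

Compound list
1 | pent-4-yn-1-ol | C#CCCCO | starting material
2 | tert-butyldimethyl(pent-4-yn-1-yloxy)silane | C#CCCCO[Si](C)(C)C(C)(C)C | intermediate
3 | oleoyl chloride, (9Z)-octadec-9-enoyl chloride | CCCCCCCC/C=C\CCCCCCCC(Cl)=O | starting material
4 | (14Z)-1-[(tert-butyldimethylsilyl)oxy]tricos-14-en-4-yn-6-one | CCCCCCCC/C=C\CCCCCCCC(=O)C#CCCCO[Si](C)(C)C(C)(C)C | intermediate
5 | ethylene glycol (ethane-1,2-diol) | OCCO | starting material
6 | (4E,14Z)-1-[(tert-butyldimethylsilyl)oxy]-4-(2-hydroxyethoxy)tricosa-4,14-dien-6-one (drawn as the E enol ether; either geometry cyclises) | CCCCCCCC/C=C\CCCCCCCC(=O)/C=C(\CCCO[Si](C)(C)C(C)(C)C)OCCO | intermediate (not isolated)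
7 | (10Z)-1-{2-[3-(tert-butyldimethylsilyloxy)propyl]-1,3-dioxolan-2-yl}nonadec-10-en-2-one | CCCCCCCC/C=C\CCCCCCCC(=O)CC1(CCCO[Si](C)(C)C(C)(C)C)OCCO1 | intermediate
8 | (10Z)-1-[2-(3-hydroxypropyl)-1,3-dioxolan-2-yl]nonadec-10-en-2-one | CCCCCCCC/C=C\CCCCCCCC(=O)CC1(CCCO)OCCO1 | intermediate
9 | 3-{2-[(10Z)-2-oxononadec-10-en-1-yl]-1,3-dioxolan-2-yl}propanal | O=CCCC1(CC(=O)CCCCCCC/C=C\CCCCCCCC)OCCO1 | intermediate
10 | (7S)-7-[(8Z)-heptadec-8-en-1-yl]-7-hydroxy-1,4-dioxaspiro[4.5]decan-8-one | CCCCCCCC/C=C\CCCCCCC[C@]1(O)CC2(OCCO2)CCC1=O | intermediate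
11 | (9S)-9-[(8Z)-heptadec-8-en-1-yl]-8,9-bis[(trimethylsilyl)oxy]-1,4-dioxaspiro[4.5]dec-7-ene | CCCCCCCC/C=C\CCCCCCC[C@]1(O[Si](C)(C)C)CC2(OCCO2)CC=C1O[Si](C)(C)C | intermediate
12 | (9S)-9-[(8Z)-heptadec-8-en-1-yl]-9-[(trimethylsilyl)oxy]-1,4-dioxaspiro[4.5]dec-6-en-8-one | CCCCCCCC/C=C\CCCCCCC[C@]1(O[Si](C)(C)C)CC2(OCCO2)C=CC1=O | intermediate
13 | (8R,9S)-9-[(8Z)-heptadec-8-en-1-yl]-9-[(trimethylsilyl)oxy]-1,4-dioxaspiro[4.5]dec-6-en-8-ol | CCCCCCCC/C=C\CCCCCCC[C@]1(O[Si](C)(C)C)CC2(OCCO2)C=C[C@H]1O | intermediate
14 | (4R,5S)-5-[(8Z)-heptadec-8-en-1-yl]-4,5-dihydroxycyclohex-2-en-1-one | CCCCCCCC/C=C\CCCCCCC[C@]1(O)CC(=O)C=C[C@H]1O | target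

Total step count: 10
Longest linear sequence: 10 steps (from pent-4-yn-1-ol 1)

Steps most likely to fail

Step 6. The carbene may discriminate poorly between the two faces of a ketone flanked by two methylene groups, or enolate aldol closure may outrun the acyl-anion addition. The fallback makes the C4–C5 bond reductively and secures the configuration by resolution. It sets out from keto-aldehyde 9. Intramolecular pinacol coupling with SmI2 (2.2 equiv, t-BuOH, THF, –78 °C to rt) should give the racemic cis-diol, rac-(7S*,8R*)-7-[(8Z)-heptadec-8-en-1-yl]-1,4-dioxaspiro[4.5]decane-7,8-diol F1. Its secondary hydroxyl alone is esterified with (2S)-methoxy(phenyl)acetic acid (EDC, DMAP, CH2Cl2, 0 °C). This gives the diastereomeric esters (7S,8R)-7-[(8Z)-heptadec-8-en-1-yl]-7-hydroxy-1,4-dioxaspiro[4.5]decan-8-yl (2S)-methoxy(phenyl)acetate F2 and (7R,8S)-7-[(8Z)-heptadec-8-en-1-yl]-7-hydroxy-1,4-dioxaspiro[4.5]decan-8-yl (2S)-methoxy(phenyl)acetate F3, which are separated on silica. Methanolysis of F2 (K2CO3, MeOH, 0 °C) frees (7S,8R)-7-[(8Z)-heptadec-8-en-1-yl]-1,4-dioxaspiro[4.5]decane-7,8-diol F4. Parikh–Doering oxidation of its secondary carbinol (SO3·pyridine, DMSO, Et3N) erases C8 and comes back to the route at ketol 10.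

Step 3. The glycol addition may stall at the open vinylogous ester 6, or be diverted by propargylic deprotonation of the ynone. The fallback uses the sulfur version of the double conjugate addition and then exchanges sulfur for oxygen. It sets out from ynone 4. Propane-1,3-dithiol with catalytic NaOMe (MeOH/CH2Cl2, –10 °C to rt) should give (10Z)-1-{2-[3-(tert-butyldimethylsilyloxy)propyl]-1,3-dithian-2-yl}nonadec-10-en-2-one F5. Oxidative dithiane exchange with PhI(OCOCF3)2 in MeCN containing ethylene glycol then gives the dioxolane directly and comes back to the route at 7.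

Step 9. Hydride delivery may be insufficiently face-selective if the conformer with the chain pseudo-axial reacts competitively, which would give the trans-diol series. The fallback replaces substrate control by catalyst control and sets out from enone 12. Corey–Bakshi–Shibata reduction with the (S)-methyl-oxazaborolidine and catecholborane (toluene, –78 °C; the Z-alkene is not hydroborated at that temperature) treats the quaternary C9 as the large flank and the vinyl carbon as the small one. It should give the (8R)-carbinol and so comes back to the route at 13; no new compound arises (F0).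

Further compounds
F1 | step 6 | rac-(7S*,8R*)-7-[(8Z)-heptadec-8-en-1-yl]-1,4-dioxaspiro[4.5]decane-7,8-diol (cis-diol, racemate, both enantiomers written) | CCCCCCCC/C=C\CCCCCCC[C@]1(O)CC2(OCCO2)CC[C@H]1O.CCCCCCCC/C=C\CCCCCCC[C@@]1(O)CC2(OCCO2)CC[C@@H]1O
F2 | step 6 | (7S,8R)-7-[(8Z)-heptadec-8-en-1-yl]-7-hydroxy-1,4-dioxaspiro[4.5]decan-8-yl (2S)-methoxy(phenyl)acetate | CCCCCCCC/C=C\CCCCCCC[C@]1(O)CC2(OCCO2)CC[C@H]1OC(=O)[C@@H](OC)c1ccccc1
F3 | step 6 | (7R,8S)-7-[(8Z)-heptadec-8-en-1-yl]-7-hydroxy-1,4-dioxaspiro[4.5]decan-8-yl (2S)-methoxy(phenyl)acetate | CCCCCCCC/C=C\CCCCCCC[C@@]1(O)CC2(OCCO2)CC[C@@H]1OC(=O)[C@@H](OC)c1ccccc1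
F4 | step 6 | (7S,8R)-7-[(8Z)-heptadec-8-en-1-yl]-1,4-dioxaspiro[4.5]decane-7,8-diol | CCCCCCCC/C=C\CCCCCCC[C@]1(O)CC2(OCCO2)CC[C@H]1O
F5 | step 3 | (10Z)-1-{2-[3-(tert-butyldimethylsilyloxy)propyl]-1,3-dithian-2-yl}nonadec-10-en-2-one | CCCCCCCC/C=C\CCCCCCCC(=O)CC1(CCCO[Si](C)(C)C(C)(C)C)SCCCS1
F0 | step 9 | none | none
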